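A small charge comes first: the flask holds 77 µM of impurity against 0.46 mM of free catalyst. Suppose each impurity takes one free catalyst out of the round, with impurity as the limiting reagent of that side reaction. Then subtract: 0.383 mM is the working catalyst, the charged [free catalyst] minus the charged [impurity].

| flask | left-handed substrate | right-handed substrate | solid reagent | free catalyst | impurity | remark | time |
|---|---|---|---|---|---|---|---|
| south-east | 0.20 M | 0.20 M | 0.44 M | 0.46 mM | 52 µM | run made earlier |  |
| west | 0.20 M | 0.20 M | 0.44 M | 0.46 mM | 120 µM | run made earlier |  |
| flask | 0.20 M | 0.20 M | 0.440 M | 0.46 mM | 77 µM |  | 25 h |

| run | time / h | left-handed product / % | right-handed product / % |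
|---|---|---|---|
| south-east | 5.00 | 6.3 | 1.1 |
| south-east | 10.0 | 16.0 | 4.5 |
| south-east | 15.0 | 25.0 | 5.8 |
| south-east | 20.0 | 33.4 | 8.0 |
| south-east | 25.0 | 41.0 | 9.5 |
| west | 2.00 | 0 | 0.9 |
| west | 6.00 | 8.2 | 1.7 |
| west | 12.0 | 18.0 | 4.9 |
| west | 20.0 | 31.6 | 8.3 |
| west | 25.0 | 39.0 | 7.9 |

(readings scatter by 1 percentage point)

- free catalyst is single-handed; left-handed substrate and right-handed substrate are mirror images of each other, charged as a racemate, each of them at the stated concentration
- given per volume of solution although it is solid: solid reagent
- what was read earlier has a scatter of 1 percentage point, one standard deviation
- at the start none of the solid reagent is in solution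
- an excess is the difference of the two amounts in percent of their sum
- an excess is below zero if the other one leads

1. left-handed product and right-handed product together, in percent of the left-handed substrate and right-handed substrate charged together, at 25 h
2. excess of left-handed product over right-handed product in the product at 25 h
3. whether the exchange between left-handed substrate and right-handed substrate keeps pace with the reaction: how far the product's excess at 25 h gets from its value without exchange to its value with instant exchange (above 80% keeps pace, below 20% hardly takes part, else lags behind)

Now bracket the flask's total at 25 h. The bound from above is the south-east run, with working catalyst 0.408 mM and total 50.5%. The bound from below is the west run, with 0.340 mM and 46.9%. The flask's working catalyst lies between them, so the bracket is 3.6 percentage points wide, and each reading carries 1 point. Tighten it with a straight line in working catalyst: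

total = 46.9% + (50.5% − 46.9%) × (0.383 mM − 0.340 mM) / (0.408 mM − 0.340 mM) = 49.2%

Without exchange, the south-east run's 41.0% of left-handed product at 25.0 h leaves 9.00% of left-handed substrate against 40.5% of right-handed substrate, yet its last interval still reads 7.6 points of left-handed product gained against 1.5 points of right-handed product. Commit to "keeps pace". Pooling the readings of both runs at 20.0 h and 25.0 h gives an excess of 62.3%.

The forecast gives 49% (45% to 53%), inside the bracket, an excess of 61% (55% to 67%) and keeps pace, saying “It does not fall, so the exchange appears to keep pace with the reaction.”

The flask gives 49.7%, an excess of 61.2%, and keeps pace, at 87% of the way.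

    partner + free catalyst + left-handed substrate → free catalyst + left-handed product (k = 97.0 /M²/min)
    partner + free catalyst + right-handed substrate → free catalyst + right-handed product (k = 22.0 /M²/min)
    left-handed substrate ⇌ right-handed substrate (k = 0.00470 /min)
    free catalyst + impurity → spent catalyst (k = 5200 /M/min)
    solid reagent ⇌ partner, rate k5*(cs5 - [partner]) while solid is left; crystals form when [partner] > cs5 (solubility = 0.0960 M, k = 0.00200 /min)

In the flask, free catalyst stands at 83.3% of its charge at 25.0 h, which is the share 83.3% that working catalyst gave, with impurity at 0%. Take the neighbour flask charged with 1.9 × 10⁻⁴ M of impurity. Its working catalyst is 0.270 mM, below the west run's, or 58.7% of the charge, and the neighbour holds 58.7% free catalyst at 25.0 h. The same line, extended, gives a total of 43.2%. The neighbour flask ends a little higher, at 44.9%, with an excess of 61.4%.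

The readings are simulated on assumed constants.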